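**Retrosynthetic overview**
1. C3'–C1'': stereoretentive Suzuki–Miyaura coupling of unprotected 3'-bromodaidzein with a (1Z,3R)-alkenylboronate, so nothing needs deprotecting at the end.
2. The boronate comes from (R)-3,7-dimethyloct-6-en-1-yne, which comes from (R)-citronellal. All ten side-chain carbons and the stereocentre are bought. The Z geometry is set by a formal trans-hydroboration.
3. 3'-Bromodaidzein comes from a 3-aryl-3-hydroxychroman-4-one by loss of water (C2=C3) and of both O-methyl groups in one BBr3 operation.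
4. Key disconnection C3–C4: the aldehyde carbon of a 2-(phenacyloxy)benzaldehyde acts as an acyl anion (NHC, Breslow intermediate) and adds to the aryl ketone carbon, so two carbonyl carbons are joined. The keto-aldehyde is made in the same flask from a salicylaldehyde and a phenacyl bromide.
5. Rings: both benzene rings are bought, with Br already at C3', so there is no regiochemical question. The pyranone is the only ring made. It is closed in the benzoin step and made unsaturated in the next step.

Assumption: commercial (R)-(+)-citronellal of ≥97 % ee is used, and it fixes the optical purity of the product.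

**Step 1**
Reactants: 1 1-(3-bromo-4-methoxyphenyl)ethan-1-one
Product: 2 2-bromo-1-(3-bromo-4-methoxyphenyl)ethan-1-one
Conditions: CuBr2 (2.1 equiv), EtOAc/CHCl3 1:1, reflux, 4 h
Reagents that add atoms: copper(II) bromide, [Cu+2].[Br-].[Br-]
Why: King–Ostrum α-bromination, in which CuBr2 brominates the enol of the aryl methyl ketone once and, unlike free Br2, leaves the anisole ring alone; no stereocentre is involved.

**Step 2**
Reactants: 2 2-bromo-1-(3-bromo-4-methoxyphenyl)ethan-1-one; 3 2-hydroxy-4-methoxybenzaldehyde (1.05 equiv)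
Product: 6 (±)-3-(3-bromo-4-methoxyphenyl)-3-hydroxy-7-methoxychroman-4-one, via keto-aldehyde 4 (not isolated), via Breslow enaminol 5 (not isolated)
Conditions: i) K2CO3 (1.5 equiv), MeCN, rt, 12 h; ii) 2-(pentafluorophenyl)-6,7-dihydro-5H-pyrrolo[2,1-c][1,2,4]triazol-2-ium BF4 (10 mol %), Ar, rt → 40 °C, 12 h
Reagents that add atoms: none
Why: Williamson O-alkylation of the only free phenol gives 4, whose aldehyde carbon the triazolylidene converts into an acyl-anion equivalent (5) that adds 6-exo to the aryl ketone carbon in an NHC-catalysed intramolecular crossed aldehyde–ketone benzoin reaction, joining two normally electrophilic carbonyl carbons as C4–C3 and closing the pyranone ring; the acidic C6F5-triazolium needs only carbonate at rt, which keeps the competing Rap–Stoermer aldol slow, and the new C3 carbinol centre is deliberately racemic (achiral catalyst) because step 3 erases it.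

**Step 3**
Reactants: 6 (±)-3-(3-bromo-4-methoxyphenyl)-3-hydroxy-7-methoxychroman-4-one
Product: 8 3-(3-bromo-4-hydroxyphenyl)-7-hydroxy-4H-chromen-4-one (3'-bromodaidzein), via dimethoxyisoflavone 7 (not isolated)
Conditions: BBr3 (6 equiv), CH2Cl2, −78 °C → rt, 16 h; then MeOH, H2O
Reagents that add atoms: none
Why: BBr3 ionises the tertiary p-anisyl-stabilised C3 carbinol so that E1 dehydration with loss of a C2–H gives the conjugated chromone 7, and it then cleaves both aryl methyl ethers (Lewis-acid ether cleavage), while the aryl bromide is inert and the racemic centre disappears.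

**Step 4**
Reactants: 9 (R)-(+)-citronellal, (3R)-3,7-dimethyloct-6-enal
Product: 11 (3R)-3,7-dimethyloct-6-en-1-yne, via alkenyl nonaflate 10 (not isolated)
Conditions: n-C4F9SO2F (1.3 equiv), P2-Et phosphazene base (2.5 equiv), DMF, −10 °C → rt
Reagents that add atoms: none
Why: One-pot aldehyde-to-alkyne conversion by O-nonaflation of the enolate followed by β-elimination of nonaflate, in which the sulfonyl fluoride present from the start traps the enolate faster than it undergoes aldol addition; only C1 and C2 take part, so the (R) centre at C3 and the trisubstituted alkene are untouched and all ten carbons are kept.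

**Step 5**
Reactants: 11 (3R)-3,7-dimethyloct-6-en-1-yne (1.2 equiv)
Product: 12 2-[(1Z,3R)-3,7-dimethylocta-1,6-dien-1-yl]-4,4,5,5-tetramethyl-1,3,2-dioxaborolane
Conditions: HBpin (1.0 equiv), [Rh(cod)Cl]2 (1.5 mol %), P(i-Pr)3 (6 mol %), Et3N (1 equiv), cyclohexane, rt
Reagents that add atoms: pinacolborane, B1OC(C)(C)C(C)(C)O1
Why: Miyaura Rh(I)/P(i-Pr)3-catalysed formal trans-hydroboration of a terminal alkyne, which runs through a rhodium vinylidene (1,2-H shift) so that boron and the alkyl chain end up cis (Z), does not touch the trisubstituted alkene at rt and leaves the sp3 C3 centre (R).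

**Step 6**
Reactants: 8 3'-bromodaidzein; 12 (1Z,3R)-alkenyl pinacol boronate (1.3 equiv)
Product: 13 7-hydroxy-3-{4-hydroxy-3-[(1Z,3R)-3,7-dimethylocta-1,6-dien-1-yl]phenyl}-4H-chromen-4-one (target)
Conditions: SPhos Pd G3 (3 mol %), K3PO4 (4 equiv), degassed THF/H2O 4:1, 50 °C; then aq. NH4Cl to pH 6
Reagents that add atoms: none
Why: Suzuki–Miyaura coupling, in which transmetalation and reductive elimination keep the alkene geometry (Z) and do not touch the allylic (R) centre, the dialkylbiarylphosphine makes oxidative addition into the electron-rich bromophenoxide feasible, and the free phenols are tolerated as phenoxides that also shield the pyranone from hydroxide.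

**Compound list**
1 | 1-(3-bromo-4-methoxyphenyl)ethan-1-one | CC(=O)c1ccc(OC)c(Br)c1 | starting material
2 | 2-bromo-1-(3-bromo-4-methoxyphenyl)ethan-1-one | BrCC(=O)c1ccc(OC)c(Br)c1 | intermediate
3 | 2-hydroxy-4-methoxybenzaldehyde | COc1ccc(C=O)c(O)c1 | starting material
4 | 2-[2-(3-bromo-4-methoxyphenyl)-2-oxoethoxy]-4-methoxybenzaldehyde | O=Cc1ccc(OC)cc1OCC(=O)c1ccc(OC)c(Br)c1 | intermediate
5 | Breslow enaminol of 4 with the C6F5-pyrrolotriazolylidene | OC(=C1N(c2c(F)c(F)c(F)c(F)c2F)N=C2CCCN12)c1ccc(OC)cc1OCC(=O)c1ccc(OC)c(Br)c1 | intermediate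
6 | (±)-3-(3-bromo-4-methoxyphenyl)-3-hydroxy-7-methoxychroman-4-one (racemic) | COc1ccc2c(c1)OCC(O)(c1ccc(OC)c(Br)c1)C2=O | intermediate
7 | 3-(3-bromo-4-methoxyphenyl)-7-methoxy-4H-chromen-4-one | COc1ccc2c(c1)occ(-c1ccc(OC)c(Br)c1)c2=O | intermediate
8 | 3-(3-bromo-4-hydroxyphenyl)-7-hydroxy-4H-chromen-4-one | Oc1ccc2c(c1)occ(-c1ccc(O)c(Br)c1)c2=O | intermediate
9 | (3R)-3,7-dimethyloct-6-enal, (R)-(+)-citronellal | CC(C)=CCC[C@@H](C)CC=O | starting material
10 | (3R)-3,7-dimethylocta-1,6-dien-1-yl nonafluorobutane-1-sulfonate (E/Z mixture) | CC(C)=CCC[C@@H](C)C=COS(=O)(=O)C(F)(F)C(F)(F)C(F)(F)C(F)(F)F | intermediate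
11 | (3R)-3,7-dimethyloct-6-en-1-yne | CC(C)=CCC[C@@H](C)C#C | intermediate
12 | 2-[(1Z,3R)-3,7-dimethylocta-1,6-dien-1-yl]-4,4,5,5-tetramethyl-1,3,2-dioxaborolane | CC(C)=CCC[C@@H](C)/C=C\B1OC(C)(C)C(C)(C)O1 | intermediate
13 | 7-hydroxy-3-{4-hydroxy-3-[(1Z,3R)-3,7-dimethylocta-1,6-dien-1-yl]phenyl}-4H-chromen-4-one | CC(C)=CCC[C@@H](C)/C=C\c1cc(-c2coc3cc(O)ccc3c2=O)ccc1O | target

**Total step count:** 6. **Longest linear sequence:** 4 (steps 1, 2, 3, 6). The side-chain branch is steps 4, 5, 6.

**Steps most likely to fail**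

Step 2 (key benzoin). The acidic OCH2 of 4 may add to the aldehyde (Rap–Stoermer aldol, giving a 2-aroylbenzofuran) faster than the electron-rich aldehyde forms 5.
- The fallback keeps an acyl-anion logic but moves the bond-forming site to C4–CH2. It sets out from 3 and comes back at 7.
- Compound 3 with propane-1,3-dithiol and BF3·OEt2 in CH2Cl2 gives 2-(1,3-dithian-2-yl)-5-methoxyphenol F1.
- Double deprotonation (n-BuLi, 2.2 equiv, THF, −30 °C) gives the Corey–Seebach anion. Alkylation with commercial 3-bromo-4-methoxybenzyl bromide gives 2-[2-(3-bromo-4-methoxybenzyl)-1,3-dithian-2-yl]-5-methoxyphenol F2.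
- Unmasking with MeI/CaCO3 in aqueous MeCN gives the deoxybenzoin 2-(3-bromo-4-methoxyphenyl)-1-(2-hydroxy-4-methoxyphenyl)ethan-1-one F3.
- DMF dimethyl acetal at 90 °C then adds C2 and closes the pyranone to 7. Here 7 is isolated and taken through the BBr3 treatment of step 3.

Step 6 (Suzuki coupling). The hindered Z-alkenylboronate may transmetalate slowly onto the bromophenoxide-derived palladium species, with protodeboronation or Z→E leakage.
- The fallback makes the Z-alkene on the arene instead and also by-passes step 5. It sets out from 8 (with 11) and comes back at 13.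
- Compound 8 with TBSCl and imidazole in DMF gives 3-[3-bromo-4-(tert-butyldimethylsilyloxy)phenyl]-7-(tert-butyldimethylsilyloxy)-4H-chromen-4-one F4. The silyl group blocks benzofuran formation.
- Sonogashira coupling with 11 (Pd(PPh3)2Cl2, CuI, Et3N/DMF, 70 °C) gives 7-(tert-butyldimethylsilyloxy)-3-{4-(tert-butyldimethylsilyloxy)-3-[(3R)-3,7-dimethyloct-6-en-1-yn-1-yl]phenyl}-4H-chromen-4-one F5.
- Lindlar semi-hydrogenation (H2, 1 atm, quinoline, EtOAc) gives the bis-silyl ether of the target, 7-(tert-butyldimethylsilyloxy)-3-{4-(tert-butyldimethylsilyloxy)-3-[(1Z,3R)-3,7-dimethylocta-1,6-dien-1-yl]phenyl}-4H-chromen-4-one F6.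
- TBAF buffered with AcOH in THF at 0 °C releases 13.

Step 4 (aldehyde to alkyne). The very strong phosphazene base may cause aldol loss, or alkyne–allene equilibration that would erode the propargylic centre.
- The fallback goes through a gem-dihalide. It sets out from 9 and comes back at 11.
- Compound 9 with preformed (PhO)3P·Br2 in CH2Cl2, −78 °C → rt, gives (6R)-8,8-dibromo-2,6-dimethyloct-2-ene F7.
- Double dehydrobromination with LDA (3.3 equiv, THF, −78 → 0 °C) and aqueous quench of the acetylide gives 11.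

**Further compounds**
F1 | step 2 | 2-(1,3-dithian-2-yl)-5-methoxyphenol | COc1ccc(C2SCCCS2)c(O)c1
F2 | step 2 | 2-[2-(3-bromo-4-methoxybenzyl)-1,3-dithian-2-yl]-5-methoxyphenol | COc1ccc(C2(Cc3ccc(OC)c(Br)c3)SCCCS2)c(O)c1
F3 | step 2 | 2-(3-bromo-4-methoxyphenyl)-1-(2-hydroxy-4-methoxyphenyl)ethan-1-one | COc1ccc(C(=O)Cc2ccc(OC)c(Br)c2)c(O)c1
F4 | step 6 | 3-[3-bromo-4-(tert-butyldimethylsilyloxy)phenyl]-7-(tert-butyldimethylsilyloxy)-4H-chromen-4-one | CC(C)(C)[Si](C)(C)Oc1ccc2c(c1)occ(-c1ccc(O[Si](C)(C)C(C)(C)C)c(Br)c1)c2=O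
F5 | step 6 | 7-(tert-butyldimethylsilyloxy)-3-{4-(tert-butyldimethylsilyloxy)-3-[(3R)-3,7-dimethyloct-6-en-1-yn-1-yl]phenyl}-4H-chromen-4-one | CC(C)=CCC[C@@H](C)C#Cc1cc(-c2coc3cc(O[Si](C)(C)C(C)(C)C)ccc3c2=O)ccc1O[Si](C)(C)C(C)(C)C
F6 | step 6 | 7-(tert-butyldimethylsilyloxy)-3-{4-(tert-butyldimethylsilyloxy)-3-[(1Z,3R)-3,7-dimethylocta-1,6-dien-1-yl]phenyl}-4H-chromen-4-one | CC(C)=CCC[C@@H](C)/C=C\c1cc(-c2coc3cc(O[Si](C)(C)C(C)(C)C)ccc3c2=O)ccc1O[Si](C)(C)C(C)(C)C
F7 | step 4 | (6R)-8,8-dibromo-2,6-dimethyloct-2-ene | CC(C)=CCC[C@@H](C)CC(Br)Br
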